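You have explained the left-handed curves, and the right-handed product is left over: small, near the scatter, and the part that sets the excess.

| flask | left-handed substrate | right-handed substrate | solid reagent | free catalyst | racemization catalyst | added ligand | remark | time |
|---|---|---|---|---|---|---|---|---|
| beta | 0.30 M | 0.30 M | 0.66 M | 3 mM | 1.5 mM | 2.9 mM | run made earlier |  |
| theta | 0.30 M | 0.30 M | 0.66 M | 3 mM | 1.5 mM | 11 mM | run made earlier |  |
| alpha | 0.30 M | 0.30 M | 0.66 M | 3 mM | 1.5 mM | 45 mM | run made earlier |  |
| amber | 0.30 M | 0.30 M | 0.660 M | 3.0 mM | 1.5 mM | 2.5 mM |  | 12 h |
| teal | 0.30 M | 0.30 M | 0.660 M | 3.0 mM | 1.5 mM | 5.0 mM |  | 12 h |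
| grey | 0.30 M | 0.30 M | 0.660 M | 3.0 mM | 1.5 mM | 10 mM |  | 12 h |
| green | 0.30 M | 0.30 M | 0.660 M | 3.0 mM | 1.5 mM | 20 mM |  | 12 h |
| red | 0.30 M | 0.30 M | 0.660 M | 3.0 mM | 1.5 mM | 40 mM |  | 12 h |

| run | time / h | left-handed product / % | right-handed product / % |
|---|---|---|---|
| beta | 1.33 | 5 | 0 |
| beta | 2.50 | 10 | 2 |
| beta | 4.00 | 20 | 2 |
| beta | 5.00 | 26 | 2 |
| beta | 6.00 | 32 | 1 |
| theta | 0.500 | 2 | 0 |
| theta | 1.50 | 6 | 0 |
| theta | 3.00 | 8 | 0 |
| theta | 4.00 | 14 | 1 |
| theta | 6.00 | 20 | 1 |
| alpha | 0.500 | 0 | 2 |
| alpha | 0.833 | 1 | 0 |
| alpha | 1.50 | 1 | 0 |
| alpha | 3.00 | 4 | 0 |
| alpha | 6.00 | 8 | 2 |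

(readings scatter by 1.5 percentage points)

- free catalyst is single-handed; left-handed substrate and right-handed substrate are mirror images of each other, charged as a racemate, each of them at the stated concentration
- given per volume of solution although it is solid: solid reagent
- at the start none of the solid reagent is in solution
- an excess is the difference of the two amounts in percent of their sum
- "hardly changes" means that all values lie within two and a half points (for a concentration: within two and a half percent of the largest)

- excess of left-handed product over right-handed product at the end for amber, teal, grey, green, red, in this order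
- how the row runs (rises all the way / falls all the way / falls, then rises / hardly changes / rises, then falls)

At 6.00 h the beta, theta and alpha flasks together hold 60.0% of left-handed product and 4.00% of right-handed product, so left over right is 15.0. Carry this product ratio, read as the selectivity factor if one catalyst makes both products. Its logarithm is 1.18. The excess is the ratio minus one over the ratio plus one, here 87.5%.

But the right-handed sum carries a scatter of 2.6 percentage points. One scatter either way moves the logarithm from 0.959 to 1.63, and the excess from 80.2% to 95.4%.

A worse objection: beta alone gives 32.0 and alpha alone 4.00, as if the ratio fell with added ligand. Yet a fixed ratio predicts 2.13% of right-handed product in beta and 0.533% in alpha. Each lies less than one scatter from its reading, so the readings can't choose. I choose by the chemistry. If both mirror-image substrates need the free catalyst, the added ligand divides both rates by one factor and drops out of the ratio.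

One doubt remains: a lagging racemization would thin the left-handed substrate and lower the ratio in the fastest flask. In beta the pace of the last stretch is 1.20 times that of the first, but this reading can't clear the doubt, since a slow start could hide a thinning. So the doubt stays open, and I expect a flat row near 87.5%.

The forecast differs: 90%, 89%, 86%, 80%, 70%, so falls all the way, with the right-handed product read as “a ligand-independent racemic background of about 0.25 %/h”.

The simulation gives 87.1%, 87.3%, 87.6%, 87.8%, 88.0%: the row hardly changes.

    partner + free catalyst + left-handed substrate → free catalyst + left-handed product (k = 13.0 M⁻² min⁻¹)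
    partner + free catalyst + right-handed substrate → free catalyst + right-handed product (k = 0.810 M⁻² min⁻¹)
    left-handed substrate + racemization catalyst ⇌ right-handed substrate + racemization catalyst, rate k3*[racemization catalyst]*[left-handed substrate] forward; the back reaction follows from the equilibrium constant (k = 7.50 M⁻¹ min⁻¹)
    free catalyst + added ligand ⇌ idle complex (K = 200 M⁻¹, k = 230 M⁻¹ min⁻¹)
    solid reagent ⇌ partner, rate k5*(cs5 - [partner]) while solid is left; crystals form when [partner] > cs5 (solubility = 0.150 M, k = 0.0120 min⁻¹)

In amber the left-handed step uses partner 14 times as fast as the right-handed step at 4.45 h and 14 times as fast at 12.0 h, beside your product ratio of 15.0 read from the earlier runs. From amber to red the free catalyst goes from 74.3% to 11.8% of its charge, and the right-handed product goes down with the left-handed one, from 4.05% to 1.14% against 58.5% to 17.9%, which leaves red's product ratio at 15.7.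

The earlier runs and the new flask were generated by integration with made-up constants; scatter was added.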